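What I carried through this flask was a leftover: the impurity takes enzyme one for one, and in the flask it is the limiting reagent of that loss. The charge of 2.0 µM less 1.0 µM of impurity leaves 1.00 µM, and this leftover, [enzyme] as charge minus impurity, is what I expected the rate to follow at first order.

| setting | Sunday's | Saturday's | Friday's | flask |
|---|---|---|---|---|
| starting material | 0.10 M | 0.10 M | 0.10 M | 0.10 M |
| enzyme | 1 µM | 4 µM | 2 µM | 2.0 µM |
| impurity | 1 µM | 1 µM | 1.5 µM | 1.0 µM |
| remark | run made earlier | run made earlier | run made earlier |  |

| run | time / min | product / % | starting material / % |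
|---|---|---|---|
| Sunday's | 8.00 | 4.0 | 95.7 |
| Sunday's | 15.0 | 4.9 | 94.9 |
| Sunday's | 25.0 | 5.4 | 95.1 |
| Sunday's | 50.0 | 6.2 | 93.5 |
| Sunday's | 90.0 | 7.0 | 93.6 |
| Saturday's | 20.0 | 69.4 | 31.2 |
| Saturday's | 40.0 | 80.8 | 19.4 |
| Saturday's | 60.0 | 84.9 | 15.5 |
| Saturday's | 80.0 | 87.6 | 13.0 |
| Saturday's | 90.0 | 88.2 | 11.6 |
| Friday's | 8.00 | 14.5 | 85.9 |
| Friday's | 25.0 | 32.5 | 67.4 |
| Friday's | 40.0 | 43.8 | 56.1 |
| Friday's | 60.0 | 53.8 | 44.9 |
| Friday's | 90.0 | 63.0 | 37.1 |

(standard deviation of a reading: 0.5 percentage points)

- the analysis behind the earlier runs scatters by 0.5 percentage points, standard deviation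

- factor on the rate of making product when 50% of the starting material are converted if enzyme is charged twice over
- factor on the rate when 50% of the starting material are converted if enzyme is charged at 10 µM instead

I read the runs as a ladder of times. The lowest rung was the loss of enzyme. Sunday's run had a leftover of 0 µM, and its product crept from 4.0% at 8.00 min to 7.0% at 90.0 min. At the pace per leftover µM in Friday's first reading, Sunday's enzyme worked for about 1.10 min, a rough reading.

The next rung was turnover. Friday's run reached 63.0% at 90.0 min on a leftover of 0.500 µM, so Saturday's, with 3.00 µM, should have reached it at 15.0 min; it stood at 69.4% at 20.0 min. Scaling by charges instead gives 45.0 min, which is too slow.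

The top rung was the bend: Saturday's run gained 0.6 percentage points between 80.0 min and 90.0 min. But with 0.10 M charged, the composition at 50% conversion is the same for every enzyme charge, so the bend cancels and the factor is the ratio of leftovers. Twice the flask's charge leaves 3.00 µM, a factor of 3.00; 10 µM leaves 9.00 µM, a factor of 9.00. Friday's run passed 50% between 40.0 min and 60.0 min, so at 10 µM I expected it after at least 2.22 min, longer than the rough 1.10 min read from Sunday's run.

The forecast gave the same 3 and 9, holding that “time scales with free enzyme”.

The simulation gives 3.00 and 9.00.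

    starting material + enzyme → product + enzyme, rate k1*[starting material]^2.5*[enzyme]/(1 + ([starting material]/Kh1)^2.5) (0.110 M, k = 33000 M⁻²·⁵ s⁻¹)
    enzyme + impurity → spent catalyst (k = 44000 M⁻¹ s⁻¹)

By 0.200 h the flask's impurity stood at 0% and its enzyme at 50.0% of the charge, the other 50.0% being spent catalyst, so the leftover was 1.00 µM. On that enzyme, starting material passed into product through 50% conversion at 25.5 min, at 0.0583 M h⁻¹, and product reached 80.2% at 2.00 h and 95.7% at 20.0 h, with the enzyme still at 50.0%. The flask charged at 10 µM, with its leftover of 9.00 µM, ran at 9.00 times that rate.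

The earlier runs and the new flask are calculated on assumed constants; the scatter is artificial.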